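If each substrate molecule consumes one reagent molecule, 1 equiv is the zero of the scale: both charges run out together, and any shortfall below that point stays behind as unreacted substrate.

- Sunday's: substrate 30 mM; reagent 0.50 equiv; free catalyst 1 mol%; run made earlier
- flask: substrate 20 mM; reagent 0.500 equiv; free catalyst 1 mol%; time 30 h

- Sunday's (time / h: substrate / %, product / %): 0.667: 86, 13; 1.33: 76, 23; 2.00: 71, 31; 2.50: 67, 28; 3.00: 64, 36

(standard deviation of a reading: 2 percentage points)

- the earlier runs do not show how much of reagent is bound; that part of a forecast is a guess
- no earlier run changes the charge of free catalyst; that part of a forecast is a guess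

- part of the substrate that has reacted at 30 h
- share of free reagent in free reagent and idle adduct together, at 30 h

On that assumption the flask has reagent as its limiting reagent and a ceiling of 50.0%, the conversion ceiling, meaning the reagent equivalents read as a percentage of the substrate. Sunday's run looks nearly the same, with 0.50 equiv and so the same ceiling, but its last reading, at 3.00 h, shows 36% product, so the readings stop below the ceiling. The flask is more dilute, yet it runs ten times as long as that last reading. Even a rate falling with the square of the dilution gives it the equivalent of 13.3 h of Sunday's time, longer than Sunday's last reading. The reckoning here therefore puts the flask close to its ceiling and offers no figure for the share.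

The forecast gives 49.3% (range 45% to 50%) and a share of 97% (range 70% to 100%), judging that “free reagent probably dominates”.

The flask gives 50.0%, on the ceiling of 50.0% and inside the forecast's range. Its share is 5.89%, which is 91 percentage points below the forecast, with [idle adduct] at 0.00400 mM.

    reagent + free catalyst → catalyst intermediate A (k = 710 M⁻¹ min⁻¹)
    catalyst intermediate A ⇌ catalyst intermediate B (K = 0.240, k = 130 min⁻¹)
    substrate + catalyst intermediate B → catalyst intermediate C (k = 110 M⁻¹ min⁻¹)
    catalyst intermediate C → released group + catalyst intermediate D (k = 440 min⁻¹)
    catalyst intermediate D ⇌ free catalyst + product (K = 0.0160 M, k = 130 min⁻¹)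
    reagent + released group ⇌ idle adduct, settled at all times (K = 1600 M⁻¹)
    reagent ⇌ dormant form (K = 5.10, k = 0.190 min⁻¹)

A neighbour flask, otherwise the same but charged with 0.850 equiv of reagent, has a ceiling of 85.0% by the same reckoning. At 30 h its substrate has reacted to 83.7%, below that ceiling, with 0.045% of its reagent and 16% of its substrate still unbound.

Readings and results are calculated for substances that don't exist.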